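Readings and results are simulated with constants of no real substance; the scatter is artificial.

A small charge of free catalyst, 4.0 mM, stands in Thursday's flask, whose starting material reads near 62.5% late in the run, yet Friday's flask, with more partner, reaches 47% by 25.0 min.

common to all: starting material 0.20 M
- Thursday's: partner 0.10 M; free catalyst 4 mM; the very flask that is asked about, followed so far
- Friday's: partner 0.15 M; free catalyst 4 mM; run made earlier
- flask: partner 0.100 M; free catalyst 4.0 mM; time 10 h

Thursday's run (percent of the starting material charged)

| time / h | target / % | starting material / % |
|---|---|---|
| 0.500 | 33 | 60 |
| 0.833 | 22 | 63 |
| 1.50 | 16 | 62 |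
| 3.00 | 16 | 63 |
| 6.00 | 18 | 62 |

Friday's run (percent of the starting material charged)

| time / min | target / % | starting material / % |
|---|---|---|
| 2.00 | 5 | 95 |
| 6.00 | 16 | 81 |
| 12.0 | 35 | 64 |
| 15.0 | 39 | 57 |
| 25.0 | 41 | 47 |

(each reading ± 2 percentage points)

- violet: at 10 h add free catalyst, 50.0% of the amount charged, then wait 3.0 h
- amber: at 10 h add partner, 100% of the amount charged, then wait 3.0 h
- grey: change nothing and wait 3.0 h more
- teal: at 10 h take out 90% of the target then present, then wait 3.0 h

* target, in percent of the starting material first charged, at 10 h
* the remedy with the largest gain of target, or "none" below 2 percentage points (violet / amber / grey / teal / none)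
* target present, with what was taken out counted in, in percent of the starting material first charged, after violet
* target present, with what was taken out counted in, in percent of the starting material first charged, after amber

- target that was removed still counts
- the numbers in the tables scatter with a standard deviation of 2 percentage points
- additions bring no volume worth counting

The reckoning here supposes that partner is used one to one with starting material and is also lost by a second path, both rates first order in partner. Dividing one rate by the other removes time, and integrating over the partner charge gives a closed result. By the readings of Thursday's flask, 37.5% of the starting material was consumed, so 0.750 is the partner yield, the starting material consumed per partner charged. Its odds, 3.00, are the useful rate over the loss rate, taken here as proportional to free catalyst and independent of starting material. Thursday's target, 17.0%, is a share 0.453 of what was consumed.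

1. Grey: Thursday's target reads 16% at 3.00 h and 18% at 6.00 h, so by hand it stays near 17.0% with no gain.
2. Violet: the reckoned rates are first order in partner, so if Thursday's plateau marks the end of partner, added catalyst by hand gains nothing.
3. Amber: by hand, a second partner charge consumes 37.5% more, which gains 17 percentage points and gives 34.0%.
4. Teal: if what stays behind returns to the share 0.453 as target, removal by hand gains 8.4 points.

The forecast gives 17%, chooses amber, and puts violet at 17% and amber at 31%, lower than the reckoning here. Its ground for amber: “Partner restarts the reaction”.

The flask gives 15.2% and amber: violet 15.2%, amber 30.7%, which is below the reckoning here. The gains are 15 points for amber and 8.1 points for teal.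

    partner + free catalyst ⇌ catalyst intermediate A (K = 55.5 M⁻¹, k = 6960 M⁻¹ min⁻¹)
    target ⇌ isomer of the product (K = 1.45, k = 0.0160 min⁻¹)
    catalyst intermediate C → free catalyst + target (k = 425 min⁻¹)
    catalyst intermediate A ⇌ catalyst intermediate B (K = 36.0, k = 1.84 min⁻¹)
    starting material + catalyst intermediate B ⇌ catalyst intermediate C (K = 4.18 M⁻¹, k = 3410 M⁻¹ min⁻¹)
    partner → decomposed reagent (k = 0.0395 min⁻¹)

In the asked flask, the catalytic steps and the decay of partner ran together, and partner, the limiting reagent, stood at 0% by 1.00 h, with 0.0253 M of decomposed reagent formed; at 10.0 h the partner yield stood at 0.747. Target relaxed towards its isomer, with a relaxation half-life of 0.427 h, shorter than the 10 h of the run, and stood at 15.3% beside 22.1% of isomer of the product at 5.00 h.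

In a neighbour flask charged with 0.0010 M of free catalyst, a quarter of the asked flask's charge, the odds become 0.750, so the partner yield is 0.429. That predicts 21.4% consumed and 9.69% target. The neighbour computes to 21.7% consumed and 8.88% target.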